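**Retrosynthetic overview**
1. Bought pieces: 1-bromoeicosane (1, the C20 part of the chain) and 3,5-dimethoxybenzyl bromide (2, the ring plus the benzylic carbon). No ring is formed; the benzene ring is purchased.
2. Supporting disconnection: the benzylic CH2–CH2 bond, made from Grignard reagent 3 (from 1) and 2 under copper catalysis, giving 1-heneicosyl-3,5-dimethoxybenzene (4).
3. Key disconnection: the phenolic C(aryl)–O bond, made last by direct anodic C–H oxygenation of 4 at C2 (ortho to the chain, para to one methoxy group).
4. The oxygen is delivered by tetramethylurea as an O-aryl isouronium salt (5), which is unmasked in the same flask to the target (6).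

Assumption: the target has no stereocentre (it is achiral), so "single enantiomer" requires no stereocontrol.

**Step 1**
Reactants: 1 1-bromoeicosane; 2 3,5-dimethoxybenzyl bromide
Product: 4 1-heneicosyl-3,5-dimethoxybenzene, via eicosylmagnesium bromide 3 (not isolated)
Conditions: 1 (1.3 equiv), Mg turnings (1.6 equiv), THF, 50 °C; then added slowly to 2 (1.0 equiv), Li2CuCl4 (3 mol%), THF, −10 °C → rt; NH4Cl aq
Reagents that add atoms: none
Why: Kochi-type copper-catalysed sp3–sp3 cross-coupling of a primary alkyl Grignard reagent with a reactive benzylic bromide joins C20 to the benzylic carbon to give the C21 chain, the aryl methyl ethers are inert, and no stereocentre is formed.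

**Step 2**
Reactants: 4 1-heneicosyl-3,5-dimethoxybenzene
Product: 6 6-n-heneicosyl-2,4-dimethoxyphenol, via O-aryl tetramethylisouronium triflate 5 (not isolated)
Conditions: undivided cell, graphite anode, Pt cathode, constant current 5 mA cm−2, 2.3 F mol−1, TfOH (1.5 equiv), dry tetramethylurea/CH2Cl2 (1:3 v/v, 0.05 M in 4), 20 °C, Ar; then NaOH (2 M aq, degassed), MeOH, 50 °C, Ar; then HCl (1 M aq)
Reagents that add atoms: tetramethylurea, CN(C)C(=O)N(C)C (its oxygen atom becomes the phenolic oxygen)
Why: Proposed new method: anodic C–H oxygenation with a urea as masked hydroxide, in which the radical cation of 4 (formed near +1.5 V vs SCE, well below the potential at which the urea is oxidised, and carrying little spin density at the meta-placed benzylic carbon) is captured by the carbonyl oxygen of tetramethylurea at C2, the site para to one methoxy group and ortho to the other where classical electrophiles attack 5-alkylresorcinol dimethyl ethers, then loses a second electron and a proton to give the cationic O-aryl isouronium salt 5, whose electron-poor oxygen substituent protects the ring from the over-oxidation to a quinone that a free para-methoxyphenol would suffer, after which hydroxide attacks the uronium carbon to release the phenol and return the urea; the closest known reaction types are the anodic C–H amination of arenes through N-arylpyridinium salts and the anodic Ritter-type acetamidation of arenes in acetonitrile, and no stereocentre is formed.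

**Compound list**
1 | 1-bromoeicosane | CCCCCCCCCCCCCCCCCCCCBr | starting material
2 | 3,5-dimethoxybenzyl bromide (1-(bromomethyl)-3,5-dimethoxybenzene) | COc1cc(CBr)cc(OC)c1 | starting material
3 | eicosylmagnesium bromide | CCCCCCCCCCCCCCCCCCCC[Mg]Br | intermediate
4 | 1-heneicosyl-3,5-dimethoxybenzene | CCCCCCCCCCCCCCCCCCCCCc1cc(OC)cc(OC)c1 | intermediate
5 | 2-(2-heneicosyl-4,6-dimethoxyphenyl)-1,1,3,3-tetramethylisouronium trifluoromethanesulfonate | CCCCCCCCCCCCCCCCCCCCCc1cc(OC)cc(OC)c1OC(N(C)C)=[N+](C)C.[O-]S(=O)(=O)C(F)(F)F | intermediate
6 | 6-n-heneicosyl-2,4-dimethoxyphenol (achiral) | CCCCCCCCCCCCCCCCCCCCCc1cc(OC)cc(OC)c1O | target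

**Totals**
Total step count: 2. Longest linear sequence: 2.

**Steps most likely to fail**
The route has only two steps, so the three risk points are the two stages of step 2 and step 1.

Risk 1, step 2, first stage (anodic C–O bond formation, the proposed new reaction). The radical cation of 4 may dimerise to a biaryl, may be oxygenated between the two methoxy groups, or may be captured too slowly by the urea. The fallback uses known chemistry, sets out from 4 and comes back at 6. Vilsmeier–Haack formylation of 4 (POCl3, DMF, 0 → 70 °C, then NaOAc aq) at the same ring position gives 2-heneicosyl-4,6-dimethoxybenzaldehyde F1. Baeyer–Villiger (Dakin-type) oxidation of this electron-rich aldehyde with mCPBA in CH2Cl2 at rt gives 2-heneicosyl-4,6-dimethoxyphenyl formate F2. Hydrolysis with KOH in degassed MeOH/THF at 0 °C and acidification gives 6.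

Risk 2, step 1 (sp3–sp3 coupling). The long-chain Grignard reagent may form sluggishly, and Wurtz-type homocoupling of either partner may consume material and complicate purification of the waxy product. The fallback sets out from 1 and comes back at 4. Heating 1 with PPh3 in toluene at 110 °C gives eicosyltriphenylphosphonium bromide F3. Deprotonation with NaN(SiMe3)2 in THF at 0 °C and Wittig olefination with commercial 3,5-dimethoxybenzaldehyde F4 gives (Z)-1-(heneicos-1-en-1-yl)-3,5-dimethoxybenzene F5, as a Z-rich mixture whose geometry is irrelevant. Hydrogenation (H2, 1 atm, Pd/C, EtOAc, rt) gives 4.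

Risk 3, step 2, second stage (release of the phenol from 5). The hindered isouronium salt may hydrolyse slowly, and the electron-rich phenoxide may be air-oxidised to a quinone in aqueous base. The fallback sets out from 5 and comes back at 6. Crude 5 is cleaved by aminolysis with pyrrolidine in CH2Cl2 at rt under Ar, which transfers the bis(dimethylamino)methylidene group to nitrogen. The liberated phenol is acetylated in the same flask (Ac2O, Et3N, DMAP) to 2-heneicosyl-4,6-dimethoxyphenyl acetate F6, which is air-stable and can be purified by chromatography. Reduction with LiAlH4 in THF at 0 °C and a quench with degassed dilute HCl gives 6.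

**Further compounds**
F1 | step 2 | 2-heneicosyl-4,6-dimethoxybenzaldehyde | CCCCCCCCCCCCCCCCCCCCCc1cc(OC)cc(OC)c1C=O
F2 | step 2 | 2-heneicosyl-4,6-dimethoxyphenyl formate | CCCCCCCCCCCCCCCCCCCCCc1cc(OC)cc(OC)c1OC=O
F3 | step 1 | eicosyltriphenylphosphonium bromide | CCCCCCCCCCCCCCCCCCCC[P+](c1ccccc1)(c1ccccc1)c1ccccc1.[Br-]
F4 | step 1 | 3,5-dimethoxybenzaldehyde | COc1cc(C=O)cc(OC)c1
F5 | step 1 | (Z)-1-(heneicos-1-en-1-yl)-3,5-dimethoxybenzene | CCCCCCCCCCCCCCCCCCC/C=C\c1cc(OC)cc(OC)c1
F6 | step 2 | 2-heneicosyl-4,6-dimethoxyphenyl acetate | CCCCCCCCCCCCCCCCCCCCCc1cc(OC)cc(OC)c1OC(C)=O
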